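Thursday's flask holds 0.622 of target per starting material spent, read from 40.0 h on. I carry this ratio, the target share, which is the overall selectivity of the flask. On the list of steps, target comes from second complex, and second complex traces back to starting material. First complex can fall back to starting material, but the list shows no step back to it from target, uncatalysed product or side product. So I reckon the reserve as target share times the c(starting material) left.

| flask | starting material | second substrate | free enzyme | temperature | remark | time |
|---|---|---|---|---|---|---|
| Thursday's | 11 mM | 11.5 mM | 0.90 µM | 30 °C | the very flask that is asked about, followed so far |  |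
| Monday's | 11 mM | 11.5 mM | 1.4 µM | 25 °C | run made earlier |  |
| flask | 11 mM | 11.5 mM | 0.90 µM | 30 °C |  | 4.0 d |

| run | time / h | target / % | starting material / % |
|---|---|---|---|
| Thursday's | 5.00 | 19.2 | 66.0 |
| Thursday's | 15.0 | 44.5 | 24.5 |
| Thursday's | 25.0 | 57.4 | 4.5 |
| Thursday's | 40.0 | 62.2 | 0.3 |
| Thursday's | 60.0 | 61.9 | 0 |
| Thursday's | 72.0 | 62.4 | 0.3 |
| Thursday's | 96.0 | 61.8 | 0.1 |
| Monday's | 3.00 | 13.3 | 81.2 |
| Monday's | 4.00 | 17.5 | 74.9 |
| Monday's | 6.00 | 25.5 | 63.6 |
| Monday's | 10.0 | 38.1 | 45.8 |
| Monday's | 15.0 | 51.3 | 27.3 |
| Monday's | 25.0 | 67.2 | 5.9 |
| Monday's | 40.0 | 72.5 | 0 |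

(readings scatter by 0.3 percentage points)

- noon: at 4.0 d raise the temperature by 25 K, then wait 30 h
- autumn: at 4.0 d take out 90 % of the target then present, then wait 30 h
- dusk: at 4.0 d add free enzyme, 50.0 % of the amount charged, then wait 30 h
- spring: change nothing and wait 30 h more
- midnight: at 4.0 d add second substrate, 100 % of the amount charged, then wait 30 h

- percentages count the starting material that a species holds: one side product counts as two
- target taken out counts as made
- the numbers in the tables scatter with a standard deviation of 0.3 percentage points
- what may be going on: first complex -> loaded enzyme + first product; free enzyme -> unfolded enzyme; starting material + target -> side product; second complex -> free enzyme + target; starting material + free enzyme <-> first complex; second substrate + loaded enzyme <-> second complex; starting material + second substrate -> uncatalysed product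
- additions bring no volume worth counting

- target, in percent of the starting material first charged, at 4.0 d
- the option that brings most further target ("none" if no option brings more than 2 percentage points) (noon / autumn / dusk / spring / midnight / none)
- target present, with what was taken out counted in, in percent of the starting material first charged, after noon
- target present, with what was taken out counted in, in percent of the starting material first charged, after dusk

Which numbers must I know well? The target share need not be good: even at 1, the reserve equals the last reading of starting material, 0.1 %. One scatter more on that reading gives 0.25 percentage points, less than the margin of 2 points. Material bound to enzyme adds little to the reserve: 0.90 µM of enzyme against c(starting material) 11 mM can hold 0.00818 % of the charge in its complexes. Monday's share, 0.725, is higher than Thursday's, so I can't borrow it. The plateau does matter, because the answer moves with it point for point. Its mean carries a scatter of 0.15 points.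

So I commit to 62.1 % now. The reserve is 0.062 points, less than the margin, so my choice is none. Going round once, I put the reserve back on the plateau and get 62.2 % after noon and after dusk.

The forecast gives 62.1 %, best none, 62.1 % after noon and 62.1 % after dusk. Its ground is that “nothing remains to convert”.

The flask gives 62.1 %, best none, 62.1 % after noon and 62.1 % after dusk.

    first complex → loaded enzyme + first product (k = 11.0 s⁻¹, Ea = 63.0 kJ mol⁻¹)
    free enzyme → unfolded enzyme (k = 8.10 × 10⁻⁷ s⁻¹, Ea = 246 kJ mol⁻¹)
    starting material + target → side product (k = 9.30 × 10⁻⁴ L mol⁻¹ s⁻¹, Ea = 62.0 kJ mol⁻¹)
    second complex → free enzyme + target (k = 0.350 s⁻¹, Ea = 79.0 kJ mol⁻¹)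
    starting material + free enzyme ⇌ first complex (K = 40.0 L mol⁻¹, k = 360 L mol⁻¹ s⁻¹, Ea = 35.0 kJ mol⁻¹, ΔH = −36.0 kJ mol⁻¹)
    second substrate + loaded enzyme ⇌ second complex (K = 98.0 L mol⁻¹, k = 280 L mol⁻¹ s⁻¹, Ea = 44.0 kJ mol⁻¹, ΔH = −35.0 kJ mol⁻¹)
    starting material + second substrate → uncatalysed product (k = 7.80 × 10⁻⁴ L mol⁻¹ s⁻¹, Ea = 77.0 kJ mol⁻¹)
    (constants at 30 °C)

In this flask, loaded enzyme holds 58.8 % of the catalyst at 9.60 h, while starting material stands at 43.3 %. By 48.0 h the step from second complex to target has >99.9 % of its turnover behind it, and starting material stands at 0 %. At 96.0 h target is still 62.1 % while unfolded enzyme has reached 18.8 %, and the share of 0.622 has 0 % of starting material to work on. The neighbour charged with 6.9 mM of second substrate has a lower target share, 0.273. It keeps 12 % of starting material, a reserve of 3.3 points, with second substrate at 0.0062 %.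

(Readings and results come from a simulation from invented constants, noise included.)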